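## Analysis of the target

Flavone numbering is used for 13 and for the atoms of all its precursors.

Agehoustin B (13) is 5,6,7,2',3',4',5'-heptamethoxyflavone. It is a 4H-chromen-4-one made of benzo ring A (C4a, C5, C6, C7, C8, C8a) and pyranone ring C (O1, C2, C3, C4, C4a, C8a), with aryl ring B (C1' to C6') on C2. Ring A carries methoxy groups on C5, C6 and C7 and its only hydrogen on C8. Ring B carries methoxy groups on C2' to C5' and its only hydrogen on C6'. There is no stereocenter, and the C2–C1' axis has one ortho substituent (C2'-OMe) facing only C3-H and O1, so it rotates freely and no configuration needs control.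

The sensitive points are three:
- The C5 methoxy group lies peri to the C4 carbonyl group and is lost to Lewis or strong Brønsted acids by chelation.
- The two very electron-rich rings are turned into quinones by oxidants.
- Ring C is opened by hot aqueous base.

The difficulty is regiochemistry and economy. Two pentasubstituted benzene rings must be joined through a three-carbon bridge. C4 must enter at C4a, the most crowded site of ring A, between C5-OMe and C8a-O1. The usual methods build ring C bond by bond and then correct its oxidation level.

The feature exploited here is the C4a–C8a bond of ring A. It is flanked by C5-OMe on one side and C8-H on the other, which is the pattern of a 3-alkoxyaryne. Such an aryne is polarised so that an oxygen nucleophile goes to C8a and a carbanion appears on C4a, exactly where O1 and C4 stand in 13. The other atoms of ring C (O1, C2, C3, C4, the carbonyl oxygen) together with ring B are, atom for atom, an arylpropiolic acid.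

A second useful feature is symmetry. The parent phenol of ring A has two homotopic ortho positions and the parent arene of ring B has two homotopic C–H positions, so the first functionalisation of each can give only one isomer.

## Retrosynthetic reasoning

**O1–C2 (13 to 12).** The enol ether bond O1–C2 is cut first, which opens 13 to its isomer, the 2-hydroxyaryl ynone 12. The alkyne of 12 already holds C2 and C3 at the oxidation level of the flavone. The forward reaction is therefore a redox-neutral 6-endo-dig conjugate addition of the C8a phenoxide to C2, with no oxidant and no acid. It has to close the six-membered ring at C2 and not a five-membered ring at C3.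

**C4–C4a and O1–C8a (12 to 11 and 10), the key cut.** Both bonds that hold the bridge on ring A are cut together. Ring A becomes aryne 11 (triple bond C4a–C8a) and everything else becomes arylpropiolic acid 10. In the forward direction 11 must insert into the C–O single bond of the carboxyl group of 10, with oxygen going to C8a and the acyl carbon to C4a.

Cuts at C2–C3, C3–C4 or C2–C1' all leave an ortho-acylphenol to be made by electrophilic acylation at the crowded C4a, under conditions that endanger C5-OMe. The cut chosen here turns the crowding into an asset, because C5-OMe steers the addition. The gain is two monocyclic fragments of similar size, three new bonds and ring C in one operation. Compound 12 need not be isolated, because it closes to 13 in the same basic medium.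

**11 to 6.** Aryne 11 cannot be stored, so it is traced back to the 2-silylaryl triflate 6, with silicon on the future C4a and triflate on the future C8a. Fluoride-induced 1,2-elimination is mild enough to coexist with a carboxylate and an ynone.

**6 to 2 and 1.** The C–Si and O–S bonds of 6 are cut back through phenolate 5, aryllithium 4 and silyl ether 3 to bromophenol 2. An O-to-C silyl shift places silicon exactly where bromine stood. The C–Br bond of 2 goes back to phenol 1, whose para position is blocked and whose two ortho positions are homotopic.

**10 to 8 and 9, and 8 to 7.** The bond between C1' and the alkyne carbon that becomes C2 is cut. This gives aryl iodide 8 and propiolic acid 9, which supplies C2, C3, C4, O1 and the carbonyl oxygen in one piece. The C–I bond of 8 goes back to arene 7, whose two C–H positions are homotopic.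

## Alternatives that were turned down

**Alternative 1: the textbook chalcone route.**
- Disconnection: C2–C3 and O1–C2.
- Forward sequence: 1 would be C-acetylated to 2'-hydroxy-4',5',6'-trimethoxyacetophenone A1. Arene 7 would be formylated to 2,3,4,5-tetramethoxybenzaldehyde A2. The two would be joined by Claisen–Schmidt condensation to the 2'-hydroxychalcone A3. The forward key step would be oxidative cyclisation of A3 to 13. The Baker–Venkataraman variant changes only the oxidation level of the ring B partner.
- Reason for rejection: its step count is comparable, so length is not the reason. Each step makes one bond. C4 enters at C4a by a Lewis-acid-mediated acylation, the conditions that endanger the methoxy group next to the new carbonyl group. A3 holds C2 and C3 at the wrong oxidation level. The correcting oxidation is hot, halogen-based and acid-releasing, and it acts in the last step on two rings prone to halogenation and quinone formation and on the labile C5-OMe. It is also the route that would be drawn first.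

**Alternative 2: carbonylative three-component annulation.**
- Disconnection: C4–C4a, C3–C4 and O1–C2.
- Forward key step: palladium-catalysed carbonylative coupling of 2-iodo-3,4,5-trimethoxyphenol A4 with 1-ethynyl-2,3,4,5-tetramethoxybenzene A5, then closure through 12.
- Reason for rejection: the C–I bond of A4 sits between C–OH and C–OMe on a ring with four donor groups, so oxidative addition to zerovalent palladium is slow. Acyl-palladium formation must then outrun direct alkynylation and a five-membered closure that would leave out C4. A5 costs one step more than 10, because it needs coupling with a capped acetylene and then uncapping. C4 must be brought in as a toxic gas under pressure. The endgame passes through the same 12, so nothing is won there.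

**Alternative 3: ring B built from a four-membered ring.**
- Disconnection: the C1'–C2' and C5'–C6' bonds of ring B. The four contiguous oxygenated carbons C2' to C5' map onto dimethyl squarate A6.
- Forward key step: addition of [4-(trimethylsilyl)but-1-en-3-yn-2-yl]lithium A7 to A6 would give the racemic 4-alkenyl-4-hydroxycyclobutenone A8. Thermolysis (Moore rearrangement: 4π opening, then 6π closure) would give hydroquinone A9.
- Reason for rejection: the mapping is attractive, but the organolithium addition forbids carrying ring C or any carbonyl group. A9 needs two further O-methylations, the precursor of A7 is not an article of commerce, and ring C would still be unbuilt. The same oxygen pattern can be bought in 7, where symmetry already solves the regiochemistry.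

Key step: step 5

Assumption: 3,4,5-trimethoxyphenol (1), 1,2,3,4-tetramethoxybenzene (7) and propiolic acid (9) are taken as catalogue chemicals.

## Route

Step 1
Reactants: 1 3,4,5-trimethoxyphenol
Product: 2 2-bromo-3,4,5-trimethoxyphenol
Conditions: NBS (1.0 equiv), MeCN, −20 to 0 °C, dark
Reagents that add atoms: N-bromosuccinimide, O=C1CCC(=O)N1Br
Why: Electrophilic aromatic bromination; the para position is blocked and the two ortho positions are homotopic, so one equivalent of a mild bromonium source can give only one monobromide. Low temperature and exclusion of light should hold back a second bromination and oxidation of the phenol.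

Step 2
Reactants: 2 2-bromo-3,4,5-trimethoxyphenol
Product: 6 3,4,5-trimethoxy-2-(trimethylsilyl)phenyl trifluoromethanesulfonate, via aryl silyl ether 3 (not isolated), via aryllithium 4 (not isolated), via lithium phenolate 5 (not isolated)
Conditions: (Me3Si)2NH, THF, 70 °C, then evaporation; n-BuLi, THF, −78 °C; Tf2O, −78 to 0 °C
Reagents that add atoms: hexamethyldisilazane, C[Si](C)(C)N[Si](C)(C)C; trifluoromethanesulfonic anhydride, O=S(=O)(OS(=O)(=O)C(F)(F)F)C(F)(F)F; n-butyllithium, [Li]CCCC (lithium of 4 and 5 only)
Why: O-silylation, bromine-lithium exchange, retro-Brook 1,3-shift of silicon from oxygen to carbon (driven by formation of the lithium phenolate) and O-triflation make up the standard one-flask route from 2-bromophenols to 2-silylaryl triflates. Silicon ends exactly where bromine stood, and a silyl group flanked by triflate and methoxy is the pattern of the usual 3-methoxybenzyne precursor.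

Step 3
Reactants: 7 1,2,3,4-tetramethoxybenzene
Product: 8 1-iodo-2,3,4,5-tetramethoxybenzene
Conditions: NIS (1.05 equiv), CF3CO2H (0.2 equiv), MeCN, 23 °C
Reagents that add atoms: N-iodosuccinimide, O=C1CCC(=O)N1I
Why: Acid-activated electrophilic iodination of a methoxyarene; the two free positions are homotopic and each is ortho and para to methoxy groups, so only one monoiodide can form. The first iodine atom deactivates and shields the neighbouring position against a second substitution.

Step 4
Reactants: 8 1-iodo-2,3,4,5-tetramethoxybenzene; 9 propiolic acid
Product: 10 3-(2,3,4,5-tetramethoxyphenyl)prop-2-ynoic acid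
Conditions: PdCl2(PPh3)2 (5 mol %), Ph2P(CH2)4PPh2 (10 mol %), DBU (2.5 equiv), DMSO, 35 °C; then aq. HCl
Reagents that add atoms: none
Why: Copper-free Sonogashira coupling of an aryl iodide with the amidinium propiolate; zerovalent palladium formed in the flask inserts into the C–I bond, and the deprotonated alkyne is transferred and reductively eliminated. The absence of copper and the low temperature should keep the carboxyl group in place.

Step 5
Reactants: 6 3,4,5-trimethoxy-2-(trimethylsilyl)phenyl trifluoromethanesulfonate (1.5 equiv); 10 3-(2,3,4,5-tetramethoxyphenyl)prop-2-ynoic acid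
Product: 13 Agehoustin B, via aryne 11 (not isolated), via hydroxy ynone 12 (not isolated)
Conditions: CsF (4 equiv), THF, 125 °C, sealed tube
Reagents that add atoms: none
Why: Fluoride attacks the silicon of 6 and triflate leaves, so aryne 11 is released slowly because CsF is barely soluble in THF, while further CsF turns 10 into its caesium carboxylate and parks the proton as bifluoride. The carboxylate oxygen should add to C8a and not to C4a, because the inductively withdrawing C5 methoxy group distorts the aryne, makes C8a the more electrophilic terminus, stabilises the developing carbanion on the adjacent C4a and shields C4a, whereas C8a is flanked only by C8-H; the weaker and opposed effects of C6-OMe and C7-OMe roughly cancel. The C4a aryl anion then attacks the ester carbonyl carbon (4-exo-trig), and the strained four-membered alkoxide collapses by cleavage of the acyl C–O bond, a net insertion of the aryne into the C–O bond of the acid (an anionic ortho-Fries type 1,3-acyl shift) that gives the phenoxide of 12. This phenoxide closes ring C by 6-endo-dig conjugate addition of O1 to C2, and protonation at C3 by bifluoride ends the cascade. The closest known reaction type is the fluoride-induced coupling of 2-silylaryl triflates with carboxylic acids to 2-hydroxyaryl ketones, which with arylpropiolic acids runs on to flavones. Three selectivities are needed: the regiochemistry of addition (secured by C5-OMe), acyl shift rather than protonation of the aryl anion or its addition to the alkyne (secured by aprotic THF at high temperature, by the slim and electrophilic alkynyl ester carbonyl group next to the anion, and by the ester conformation that turns the alkyne away from ring A), and 6-endo rather than 5-exo closure (secured by the Michael polarisation of the ynone and by reversibility at 125 °C, which leads to the more stable pyranone). No stereocenter is formed, and the seven methyl ethers meet neither acid nor oxidant.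

## Compound list

1 | 3,4,5-trimethoxyphenol | COc1cc(O)cc(OC)c1OC | starting material
2 | 2-bromo-3,4,5-trimethoxyphenol | COc1cc(O)c(Br)c(OC)c1OC | intermediate
3 | (2-bromo-3,4,5-trimethoxyphenoxy)trimethylsilane | COc1cc(O[Si](C)(C)C)c(Br)c(OC)c1OC | intermediate
4 | [2,3,4-trimethoxy-6-(trimethylsilyloxy)phenyl]lithium | COc1cc(O[Si](C)(C)C)c([Li])c(OC)c1OC | intermediate
5 | lithium 3,4,5-trimethoxy-2-(trimethylsilyl)phenolate | COc1cc([O-])c([Si](C)(C)C)c(OC)c1OC.[Li+] | intermediate
6 | 3,4,5-trimethoxy-2-(trimethylsilyl)phenyl trifluoromethanesulfonate | COc1cc(OS(=O)(=O)C(F)(F)F)c([Si](C)(C)C)c(OC)c1OC | intermediate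
7 | 1,2,3,4-tetramethoxybenzene | COc1ccc(OC)c(OC)c1OC | starting material
8 | 1-iodo-2,3,4,5-tetramethoxybenzene | COc1cc(I)c(OC)c(OC)c1OC | intermediate
9 | propiolic acid | C#CC(=O)O | starting material
10 | 3-(2,3,4,5-tetramethoxyphenyl)prop-2-ynoic acid | COc1cc(C#CC(=O)O)c(OC)c(OC)c1OC | intermediate
11 | 3,4,5-trimethoxybenzyne (1,2-didehydro-3,4,5-trimethoxybenzene) | COC1=C(OC)C(OC)=CC#C1 | intermediate
12 | 1-(2-hydroxy-4,5,6-trimethoxyphenyl)-3-(2,3,4,5-tetramethoxyphenyl)prop-2-yn-1-one | COc1cc(O)c(C(=O)C#Cc2cc(OC)c(OC)c(OC)c2OC)c(OC)c1OC | intermediate
13 | Agehoustin B, 5,6,7-trimethoxy-2-(2,3,4,5-tetramethoxyphenyl)-4H-chromen-4-one | COc1cc(-c2cc(=O)c3c(OC)c(OC)c(OC)cc3o2)c(OC)c(OC)c1OC | target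

## Step count and least certain steps

Total step count: 5. Longest linear sequence: 3 steps (1 to 2 to 6 to 13, or 7 to 8 to 10 to 13).

**Step 5 (key step).**
- Main risk: premature protonation of the C4a aryl anion before it reaches the ester carbonyl group. The sequence would then stop at plain O-arylation without the C4–C4a bond. The anion is very basic, bifluoride is at hand, and C5-OMe crowds the anion.
- Further risks: thermal loss of CO2 from the caesium propiolate at 125 °C, O-arylation of the phenoxide by excess aryne, and partial closure in the 5-exo mode.
- Fallback: polar acylation replaces the aryne insertion. It sets out from 2 and 10 and comes back to the route at 12. Compound 2 is protected with MeOCH2Cl and i-Pr2NEt as 2-bromo-3,4,5-trimethoxy-1-(methoxymethoxy)benzene F1. Acid 10 is condensed with MeNH(OMe)·HCl and a carbodiimide to the Weinreb amide N-methoxy-N-methyl-3-(2,3,4,5-tetramethoxyphenyl)prop-2-ynamide F2. Bromine-lithium exchange of F1 with n-BuLi at −78 °C gives [2,3,4-trimethoxy-6-(methoxymethoxy)phenyl]lithium F3. F3 is acylated by F2 to 1-[2-(methoxymethoxy)-4,5,6-trimethoxyphenyl]-3-(2,3,4,5-tetramethoxyphenyl)prop-2-yn-1-one F4. Dilute HCl in MeOH removes the acetal and gives 12, which is closed to 13 with catalytic 4-dimethylaminopyridine in DMF.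

**Step 4.**
- Main risk: decarboxylation of the product on palladium followed by a second arylation of the freed alkyne, favoured if the slow oxidative addition to the electron-rich, ortho-substituted iodide forces a higher temperature.
- Fallback: the carboxyl carbon is attached last. It sets out from 8 and comes back at 10. Sonogashira coupling of 8 with ethynyltrimethylsilane (PdCl2(PPh3)2, CuI, Et3N) gives trimethyl[(2,3,4,5-tetramethoxyphenyl)ethynyl]silane F5. Desilylative carboxylation with CsF under CO2 (1 atm) in DMSO, followed by acidification, gives 10.

**Step 2.**
- Main risk: loss of aryllithium 4 by protonation or by alkylation with the butyl bromide formed in the exchange before silicon has migrated into the crowded site next to the methoxy group. Attack of n-BuLi on silicon instead of bromine is a second risk.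
- Fallback: intermolecular C-silylation replaces the intramolecular shift. It sets out from 2 and comes back at 5. Deprotonation with n-BuLi and exchange with t-BuLi (2 equiv) gives lithium 2-lithio-3,4,5-trimethoxyphenolate F6. Me3SiCl in excess converts F6 into trimethyl[2,3,4-trimethoxy-6-(trimethylsilyloxy)phenyl]silane F7, which can be purified. MeLi then cleaves only the O–Si bond and gives 5, which is triflated with Tf2O to 6.

**Step 1.**
- Main risk: a second bromination at the other ortho position, and oxidation of the very electron-rich phenol to a quinone by the N-bromo reagent.
- Fallback: directed ortho-metalation replaces electrophilic halogenation. It sets out from 1 and comes back at 6, bypassing steps 1 and 2. Compound 1 is carbamoylated (Et2NC(O)Cl, NaH) to 3,4,5-trimethoxyphenyl diethylcarbamate F8. s-BuLi and TMEDA at −78 °C metalate one of the two homotopic positions between the carbamate and methoxy groups, giving 2-lithio-3,4,5-trimethoxyphenyl diethylcarbamate F9. Me3SiCl gives 3,4,5-trimethoxy-2-(trimethylsilyl)phenyl diethylcarbamate F10. LiAlH4 cleaves the carbamate to 3,4,5-trimethoxy-2-(trimethylsilyl)phenol F11, and Tf2O with pyridine gives 6.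

## Further compounds

F1 | step 5 | 2-bromo-3,4,5-trimethoxy-1-(methoxymethoxy)benzene | COCOc1cc(OC)c(OC)c(OC)c1Br
F2 | step 5 | N-methoxy-N-methyl-3-(2,3,4,5-tetramethoxyphenyl)prop-2-ynamide | COc1cc(C#CC(=O)N(C)OC)c(OC)c(OC)c1OC
F3 | step 5 | [2,3,4-trimethoxy-6-(methoxymethoxy)phenyl]lithium | COCOc1cc(OC)c(OC)c(OC)c1[Li]
F4 | step 5 | 1-[2-(methoxymethoxy)-4,5,6-trimethoxyphenyl]-3-(2,3,4,5-tetramethoxyphenyl)prop-2-yn-1-one | COCOc1cc(OC)c(OC)c(OC)c1C(=O)C#Cc1cc(OC)c(OC)c(OC)c1OC
F5 | step 4 | trimethyl[(2,3,4,5-tetramethoxyphenyl)ethynyl]silane | COc1cc(C#C[Si](C)(C)C)c(OC)c(OC)c1OC
F6 | step 2 | lithium 2-lithio-3,4,5-trimethoxyphenolate | COc1cc([O-])c([Li])c(OC)c1OC.[Li+]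
F7 | step 2 | trimethyl[2,3,4-trimethoxy-6-(trimethylsilyloxy)phenyl]silane | COc1cc(O[Si](C)(C)C)c([Si](C)(C)C)c(OC)c1OC
F8 | step 1 | 3,4,5-trimethoxyphenyl diethylcarbamate | CCN(CC)C(=O)Oc1cc(OC)c(OC)c(OC)c1
F9 | step 1 | 2-lithio-3,4,5-trimethoxyphenyl diethylcarbamate | CCN(CC)C(=O)Oc1cc(OC)c(OC)c(OC)c1[Li]
F10 | step 1 | 3,4,5-trimethoxy-2-(trimethylsilyl)phenyl diethylcarbamate | CCN(CC)C(=O)Oc1cc(OC)c(OC)c(OC)c1[Si](C)(C)C
F11 | step 1 | 3,4,5-trimethoxy-2-(trimethylsilyl)phenol | COc1cc(O)c([Si](C)(C)C)c(OC)c1OC
A1 | alternative 1 | 1-(2-hydroxy-4,5,6-trimethoxyphenyl)ethan-1-one | CC(=O)c1c(O)cc(OC)c(OC)c1OC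
A2 | alternative 1 | 2,3,4,5-tetramethoxybenzaldehyde | COc1cc(C=O)c(OC)c(OC)c1OC
A3 | alternative 1 | (E)-1-(2-hydroxy-4,5,6-trimethoxyphenyl)-3-(2,3,4,5-tetramethoxyphenyl)prop-2-en-1-one | COc1cc(O)c(C(=O)/C=C/c2cc(OC)c(OC)c(OC)c2OC)c(OC)c1OC
A4 | alternative 2 | 2-iodo-3,4,5-trimethoxyphenol | COc1cc(O)c(I)c(OC)c1OC
A5 | alternative 2 | 1-ethynyl-2,3,4,5-tetramethoxybenzene | C#Cc1cc(OC)c(OC)c(OC)c1OC
A6 | alternative 3 | dimethyl squarate (3,4-dimethoxycyclobut-3-ene-1,2-dione) | COC1=C(OC)C(=O)C1=O
A7 | alternative 3 | [4-(trimethylsilyl)but-1-en-3-yn-2-yl]lithium | [Li]C(=C)C#C[Si](C)(C)C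
A8 | alternative 3 | 4-hydroxy-2,3-dimethoxy-4-[4-(trimethylsilyl)but-1-en-3-yn-2-yl]cyclobut-2-en-1-one (racemic) | COC1=C(OC)C(O)(C(=C)C#C[Si](C)(C)C)C1=O
A9 | alternative 3 | 2,3-dimethoxy-5-[(trimethylsilyl)ethynyl]benzene-1,4-diol | COc1c(O)cc(C#C[Si](C)(C)C)c(O)c1OC
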